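The 1-methylcyclohexene ring (C1 bears the methyl group, C6 is the CH2) holds its C1=C2 double bond opposite the C4–C5 bond. C3, C4 and C5 carry stilbenyl, aroyl and aryl groups all-trans. This is the retron of the presumed biosynthetic [4+2] union of a dehydroprenylstilbene with a 2'-hydroxychalcone. Cutting C5–C6 (aryl-bearing CH to ring CH2) together with C3–C4 leads to diene 15 and chalcone 5, both masked as acetates. The free hydroxyl ortho to the ketone on the benzoyl ring chelates a boron centre that bears (S)-VANOL. One exo- and face-selective cycloaddition therefore closes the ring and sets all three stereocentres. Mild methanolysis of seven acetates ends the route.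

Key step: step 10

Numbering used throughout: C1 (methyl-bearing sp2 carbon), C2 (=CH), C3 (CH-stilbenyl), C4 (CH-aroyl), C5 (CH-aryl), C6 (CH2).
Assumption: the facial bias of the (S)-VANOL spiroborate is taken from a quadrant model (a naphthalene wall over the Re face of the s-cis enone); the ligand antipode is equally available should the sense prove opposite.

Step 1
Reactants: 1 2,4-dihydroxyacetophenone
Product: 2 4-acetyl-3-hydroxyphenyl acetate
Conditions: Ac2O (1.0 equiv), pyridine, 0 °C
Reagents that add atoms: acetic anhydride, CC(=O)OC(C)=O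
Why: Selective O-acylation, because the 2-hydroxyl is held in a hydrogen bond to the ketone and is far less nucleophilic, so one equivalent of anhydride should acetylate only the 4-hydroxyl.

Step 2
Reactants: 3 2,4-dihydroxybenzaldehyde
Product: 4 4-formylbenzene-1,3-diyl diacetate
Conditions: Ac2O (2.5 equiv), DMAP (cat.), pyridine, 0 °C to rt
Reagents that add atoms: acetic anhydride, CC(=O)OC(C)=O
Why: Exhaustive O-acylation under nucleophilic catalysis should cap both phenols while the aldehyde stays inert in basic medium.

Step 3
Reactants: 2 4-acetyl-3-hydroxyphenyl acetate; 4 4-formylbenzene-1,3-diyl diacetate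
Product: 5 (E)-4-[3-(4-acetoxy-2-hydroxyphenyl)-3-oxoprop-1-enyl]benzene-1,3-diyl diacetate (2'-hydroxy-2,4,4'-triacetoxychalcone)
Conditions: BF3·OEt2 (50 mol%), 1,4-dioxane, rt; then H2O
Reagents that add atoms: none
Why: Lewis-acid-mediated Claisen–Schmidt condensation, in which boron-assisted enolisation of the methyl ketone, aldol addition to the activated electron-poor aldehyde and dehydration should give the conjugated E-enone under non-basic conditions that aryl acetates tolerate.

Step 4
Reactants: 6 3,5-dihydroxybenzaldehyde
Product: 8 5-vinylbenzene-1,3-diyl diacetate, via dipotassium 5-vinylresorcinolate 7 (not isolated)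
Conditions: MePPh3Br (1.3 equiv), KOtBu (3.4 equiv), THF, 0 °C to rt; then Ac2O (4 equiv), 0 °C
Reagents that add atoms: methyltriphenylphosphonium bromide, C[P+](c1ccccc1)(c1ccccc1)c1ccccc1.[Br-]; acetic anhydride, CC(=O)OC(C)=O; potassium tert-butoxide, CC(C)(C)[O-].[K+] (potassium in 7 only)
Why: Wittig methylenation tolerates the two meta-phenoxides, which are not conjugated with the aldehyde, and quenching the polymerisation-prone vinylresorcinolate with anhydride in the same flask should deliver the stable diacetate.

Step 5
Reactants: 9 4-bromobenzene-1,3-diol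
Product: 10 4-bromo-6-iodobenzene-1,3-diol
Conditions: ICl (1.0 equiv), Et2O, 0 °C to rt; aq. Na2SO3 wash
Reagents that add atoms: iodine monochloride, ClI
Why: Electrophilic aromatic iodination should go to C6, which is ortho to one hydroxyl and para to the other and is less crowded than C2 between the two hydroxyls.

Step 6
Reactants: 10 4-bromo-6-iodobenzene-1,3-diol
Product: 11 4-bromo-6-iodobenzene-1,3-diyl diacetate
Conditions: Ac2O (2.5 equiv), pyridine, rt
Reagents that add atoms: acetic anhydride, CC(=O)OC(C)=O
Why: Plain O-acylation of both phenols installs the protecting group that is carried to the end of the route.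

Step 7
Reactants: 11 4-bromo-6-iodobenzene-1,3-diyl diacetate; 8 5-vinylbenzene-1,3-diyl diacetate
Product: 12 4-bromo-6-[(E)-3,5-diacetoxystyryl]benzene-1,3-diyl diacetate
Conditions: Pd(OAc)2 (3 mol%), PPh3 (6 mol%), Et3N (2 equiv), MeCN, 80 °C
Reagents that add atoms: none
Why: Mizoroki–Heck reaction, in which zerovalent palladium inserts into the carbon–iodine bond much faster than into the carbon–bromine bond, syn carbopalladation at the terminal carbon and syn β-hydride elimination give the E-stilbene, and the amine base spares the acetates.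

Step 8
Reactants: 13 2-methylbut-1-en-3-yne
Product: 14 (E)-4,4,5,5-tetramethyl-2-(3-methylbuta-1,3-dienyl)-1,3,2-dioxaborolane
Conditions: HBpin (1.05 equiv), Cp2ZrHCl (5 mol%), Et3N (5 mol%), CH2Cl2, rt, sealed vessel
Reagents that add atoms: pinacolborane, CC1(C)OBOC1(C)C
Why: Catalysed hydroboration, in which syn hydrozirconation places the metal on the terminal alkyne carbon and exchange with pinacolborane should give the E-dienylboronate while the 1,1-disubstituted alkene stays untouched.

Step 9
Reactants: 12 4-bromo-6-[(E)-3,5-diacetoxystyryl]benzene-1,3-diyl diacetate; 14 (E)-dienyl pinacol boronate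
Product: 15 4-[(E)-3,5-diacetoxystyryl]-6-[(E)-3-methylbuta-1,3-dienyl]benzene-1,3-diyl diacetate
Conditions: Pd(dppf)Cl2 (5 mol%), CsF (2.5 equiv), BHT (cat.), anhydrous 1,4-dioxane, 70 °C
Reagents that add atoms: none
Why: Fluoride-activated Suzuki–Miyaura coupling transfers the alkenyl group with retention of its E geometry, and the water-free fluoride base should leave the four aryl acetates in place.

Step 10
Reactants: 5 2'-hydroxy-2,4,4'-triacetoxychalcone; 15 dienylstilbene tetraacetate
Product: 18 all-trans (3R,4R,5S) cycloadduct heptaacetate, via chalcone spiroborate 16 (not isolated), via cycloadduct spiroborate 17 (not isolated)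
Conditions: (S)-VANOL (1.2 equiv), BH3·THF (1.2 equiv), AcOH (1.2 equiv), THF, rt until H2 evolution ends; 5 (1.0 equiv), rt; volatiles off in vacuo; 15 (1.2 equiv), 5 Å MS, PhCF3, rt; H2O work-up
Reagents that add atoms: (S)-VANOL, Oc1c(-c2c(O)c3ccccc3cc2-c2ccccc2)c(-c2ccccc2)cc2ccccc12, and borane–THF, B.C1CCOC1 (both in 16 and 17 only; neither leaves atoms in 18)
Why: The free ortho-hydroxyl and the ketone oxygen of 5 displace acetate from the (S)-VANOL acetoxyborane to give the tetracoordinate spiroborate 16, whose lowered LUMO lets s-cis 15 add in a concerted but asynchronous normal-demand Diels–Alder reaction in which the C5–C6 bond (enone β-carbon to the CH2 terminus of the diene) runs ahead of the C3–C4 bond. The closest known reaction type is the chiral diol/boron-promoted cycloaddition of 2'-hydroxychalcones with 1-aryl-3-methylbuta-1,3-dienes, which copies the presumed biosynthesis of this skeleton. The only ring closed is the six-membered carbocycle, by intermolecular suprafacial–suprafacial [4+2] addition that makes both sigma bonds in one operation. C4/C5 trans is carried over from the E geometry of the chalcone, C3/C4 trans comes from the exo transition state, in which the methyl-bearing diene carbons turn away from the vaulted naphthalene walls while the flat aryl ring of 15 lies under the boron chelate, and the absolute sense comes from the ligand, which covers the Re face at the α- and β-carbons of the s-cis enone so that the diene adds to the Si face and gives 3R,4R,5S. Regioselectivity is secured because the aryl group on the diene terminus and the methyl group on the inner carbon both place the largest HOMO coefficient on the CH2 terminus, which pairs with the β-carbon, and chemoselectivity because only the chelated enone is activated and the stilbene double bond belongs to no s-cis diene. Any endo adduct should be removable on silica gel, and hydrolysis of 17 on work-up returns the ligand.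

Step 11
Reactants: 18 all-trans (3R,4R,5S) cycloadduct heptaacetate
Product: 19 target, (3R,4R,5S)-configured all-trans adduct with eight free phenols
Conditions: K2CO3 (8 equiv), degassed MeOH, argon, 0 °C to rt; then 1 M HCl to pH 5
Reagents that add atoms: none
Why: Base-mediated transesterification removes all seven aryl acetates without acid, so phenol addition to the ring alkene and ketal formation are avoided, and C4 next to the ketone is safe because the all-equatorial all-trans isomer is the thermodynamic epimer.

Compound list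
1 | 2,4-dihydroxyacetophenone | CC(=O)c1ccc(O)cc1O | starting material
2 | 4-acetyl-3-hydroxyphenyl acetate | CC(=O)Oc1ccc(C(C)=O)c(O)c1 | intermediate
3 | 2,4-dihydroxybenzaldehyde | O=Cc1ccc(O)cc1O | starting material
4 | 4-formylbenzene-1,3-diyl diacetate | CC(=O)Oc1ccc(C=O)c(OC(C)=O)c1 | intermediate
5 | (E)-4-[3-(4-acetoxy-2-hydroxyphenyl)-3-oxoprop-1-enyl]benzene-1,3-diyl diacetate | CC(=O)Oc1ccc(C(=O)/C=C/c2ccc(OC(C)=O)cc2OC(C)=O)c(O)c1 | intermediate
6 | 3,5-dihydroxybenzaldehyde | O=Cc1cc(O)cc(O)c1 | starting material
7 | dipotassium 5-vinylbenzene-1,3-diolate (not isolated) | C=Cc1cc([O-])cc([O-])c1.[K+].[K+] | intermediate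
8 | 5-vinylbenzene-1,3-diyl diacetate | C=Cc1cc(OC(C)=O)cc(OC(C)=O)c1 | intermediate
9 | 4-bromobenzene-1,3-diol | Oc1ccc(Br)c(O)c1 | starting material
10 | 4-bromo-6-iodobenzene-1,3-diol | Oc1cc(O)c(I)cc1Br | intermediate
11 | 4-bromo-6-iodobenzene-1,3-diyl diacetate | CC(=O)Oc1cc(OC(C)=O)c(I)cc1Br | intermediate
12 | 4-bromo-6-[(E)-3,5-diacetoxystyryl]benzene-1,3-diyl diacetate | CC(=O)Oc1cc(OC(C)=O)c(/C=C/c2cc(OC(C)=O)cc(OC(C)=O)c2)cc1Br | intermediate
13 | 2-methylbut-1-en-3-yne | C#CC(C)=C | starting material
14 | (E)-4,4,5,5-tetramethyl-2-(3-methylbuta-1,3-dienyl)-1,3,2-dioxaborolane | CC(=C)/C=C/B1OC(C)(C)C(C)(C)O1 | intermediate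
15 | 4-[(E)-3,5-diacetoxystyryl]-6-[(E)-3-methylbuta-1,3-dienyl]benzene-1,3-diyl diacetate | CC(=C)/C=C/c1cc(/C=C/c2cc(OC(C)=O)cc(OC(C)=O)c2)c(OC(C)=O)cc1OC(C)=O | intermediate
16 | spiroborate of chalcone 5 (phenolate and ketone oxygen on boron) with (S)-VANOL; axial chirality S, not expressible in SMILES; not isolated | CC(=O)Oc1ccc(/C=C/C2=[O+][B-]3(Oc4cc(OC(C)=O)ccc42)Oc2c(c(-c4ccccc4)cc4ccccc24)-c2c(O3)c4ccccc4cc2-c2ccccc2)c(OC(C)=O)c1 | intermediate
17 | spiroborate of the (3R,4R,5S) cycloadduct with (S)-VANOL; axial chirality S, not expressible in SMILES; not isolated | CC1=C[C@@H](c2cc(/C=C/c3cc(OC(C)=O)cc(OC(C)=O)c3)c(OC(C)=O)cc2OC(C)=O)[C@H](C2=[O+][B-]3(Oc4cc(OC(C)=O)ccc42)Oc2c(c(-c4ccccc4)cc4ccccc24)-c2c(O3)c4ccccc4cc2-c2ccccc2)[C@@H](c2ccc(OC(C)=O)cc2OC(C)=O)C1 | intermediate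
18 | all-trans (3R,4R,5S) cycloadduct heptaacetate, free hydroxyl ortho to the ketone | CC1=C[C@@H](c2cc(/C=C/c3cc(OC(C)=O)cc(OC(C)=O)c3)c(OC(C)=O)cc2OC(C)=O)[C@H](C(=O)c2ccc(OC(C)=O)cc2O)[C@@H](c2ccc(OC(C)=O)cc2OC(C)=O)C1 | intermediate
19 | target: (3R,4R,5S)-4-(2,4-dihydroxybenzoyl)-5-(2,4-dihydroxyphenyl)-3-{2,4-dihydroxy-5-[(E)-3,5-dihydroxystyryl]phenyl}-1-methylcyclohex-1-ene | CC1=C[C@@H](c2cc(/C=C/c3cc(O)cc(O)c3)c(O)cc2O)[C@H](C(=O)c2ccc(O)cc2O)[C@@H](c2ccc(O)cc2O)C1 | target

Total step count: 11. Longest linear sequence: 6 steps (steps 5, 6, 7, 9, 10 and 11, from 9).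

Steps most likely to fail

Step 10.
- **Risk:** The exo preference may be too weak. The ligand may shield one enone face incompletely. The acetoxy groups lower the diene HOMO, so the cycloaddition may be slow enough for the diene to polymerise.
- **Fallback:** It sets out from 5 and 15 and comes back at 18. The chiral boron reagent is given up. The two partners are combined under achiral catalysis by zerovalent silver particles on silica gel (made from AgBF4 and Bu4NBH4) in CH2Cl2 at 50 °C. The exo and endo racemates are parted on silica gel. The racemic all-trans cycloadduct heptaacetate F1 is then resolved by preparative HPLC on a polysaccharide-based chiral stationary phase, and its 3R,4R,5S enantiomer is 18.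

Step 3.
- **Risk:** The Lewis acid may cause migration or loss of the ortho-acetyl group, followed by cyclisation towards flavylium-type species. Boron may be retained at the chelating site, and dehydration may stay incomplete.
- **Fallback:** It sets out from 1 and 3 and comes back at 5, and it moves the condensation to classical basic conditions with base-stable ethers.
  - MOMCl and K2CO3 in acetone convert 1 into 1-[2-hydroxy-4-(methoxymethoxy)phenyl]ethanone F2.
  - MOMCl and iPr2NEt in CH2Cl2 convert 3 into 2,4-bis(methoxymethoxy)benzaldehyde F3.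
  - KOH in EtOH joins the two to (E)-2'-hydroxy-2,4,4'-tris(methoxymethoxy)chalcone F4.
  - HCl in MeOH frees (E)-2,2',4,4'-tetrahydroxychalcone F5.
  - Ac2O (3 equiv) in pyridine at 0 °C acetylates the three unchelated phenols to give 5.

Step 9.
- **Risk:** Fluoride may strip acetyl groups, the dienylboronate may protodeboronate, and the product diene may dimerise or polymerise at the coupling temperature.
- **Fallback:** It sets out from 12 and comes back at 15, and it builds the diene from an alcohol instead of a boron reagent. A Heck reaction of 12 with 2-methylbut-3-en-2-ol (Pd(OAc)2, P(o-tol)3, Et3N, DMF, 100 °C) gives 4-[(E)-3,5-diacetoxystyryl]-6-[(E)-3-hydroxy-3-methylbut-1-enyl]benzene-1,3-diyl diacetate F6. Dehydration of this tertiary allylic alcohol with catalytic PPTS in toluene at 80 °C over molecular sieves gives 15.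

Further compounds
F1 | step 10 | racemic all-trans cycloadduct heptaacetate (both enantiomers) | CC1=C[C@@H](c2cc(/C=C/c3cc(OC(C)=O)cc(OC(C)=O)c3)c(OC(C)=O)cc2OC(C)=O)[C@H](C(=O)c2ccc(OC(C)=O)cc2O)[C@@H](c2ccc(OC(C)=O)cc2OC(C)=O)C1.CC1=C[C@H](c2cc(/C=C/c3cc(OC(C)=O)cc(OC(C)=O)c3)c(OC(C)=O)cc2OC(C)=O)[C@@H](C(=O)c2ccc(OC(C)=O)cc2O)[C@H](c2ccc(OC(C)=O)cc2OC(C)=O)C1
F2 | step 3 | 1-[2-hydroxy-4-(methoxymethoxy)phenyl]ethanone | COCOc1ccc(C(C)=O)c(O)c1
F3 | step 3 | 2,4-bis(methoxymethoxy)benzaldehyde | COCOc1ccc(C=O)c(OCOC)c1
F4 | step 3 | (E)-2'-hydroxy-2,4,4'-tris(methoxymethoxy)chalcone | COCOc1ccc(C(=O)/C=C/c2ccc(OCOC)cc2OCOC)c(O)c1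
F5 | step 3 | (E)-2,2',4,4'-tetrahydroxychalcone | O=C(/C=C/c1ccc(O)cc1O)c1ccc(O)cc1O
F6 | step 9 | 4-[(E)-3,5-diacetoxystyryl]-6-[(E)-3-hydroxy-3-methylbut-1-enyl]benzene-1,3-diyl diacetate | CC(C)(O)/C=C/c1cc(/C=C/c2cc(OC(C)=O)cc(OC(C)=O)c2)c(OC(C)=O)cc1OC(C)=O
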